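Assumption (chemistry): in step 10 the (Sa,Sc,Sc) phosphoramidite is taken to give the (S)-ether, by analogy with the usual sense of induction for heteroatom nucleophiles on cinnamyl carbonates. If a model run with 15 and cinnamyl methyl carbonate shows the opposite sense, the (Ra,Rc,Rc) ligand is used and nothing else changes.

Check of structures: 17, 18, 19 and 20 share the same constitution around rings A, B and C (O5 benzyl or H, O7 methyl, ring B para-oxygen, catechol ring O-aryl next to O-benzyl or OH). C2 is S in all four, because the order O > aryl > C3 > H holds whether C3 is vinyl, enol ether or methylene. No structure needs to be changed.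

## Structural features

The target is a C–O–C linked biflavonoid. A (2S)-flavanone (rings A, B, C; 5-OH, 7-OMe) and a flavone (benzo ring D, pyranone ring E, aryl ring F; 5,7-dihydroxy) are joined by a diaryl ether between C4′ of ring B and C3 of the catechol-type ring F, whose C4 bears a free hydroxyl and whose C1 bears the flavone C2. The only stereocentre is C2 of ring C, with no neighbouring stereocentre; it is benzylic, carries the ring oxygen O1 and lies β to the C4 ketone. This makes it the fragile point: any base that enolises C3 can expel O1 (E1cB, retro-oxa-Michael) to a 2′-hydroxychalcone that recloses as racemate, and strong acid can ionise the same benzylic C–O bond. Further sensitive groups are the four free phenols, the flavone pyranone (opened by hydroxide, attacked by hydride and organometallic reagents) and the single methyl ether at O7, which must stay distinct from five other phenolic oxygens. The diaryl ether is robust and easy, because ring B can carry a para carbonyl group that activates a fluoride for displacement. The real difficulty is to create C2 as one enantiomer and to close ring C without an enolate or enone ever standing next to it, in a molecule that already holds a complete second flavonoid. The key step exploits the C3–C4 bond of ring C: C4 is a ketone carbon on C4a of ring A and C3 is a methylene next to C2, so the ketone can be carried as a silyl enol ether C3=C4, made by metathesis between a vinyl group on C2 and a 1-silyloxyvinyl group on C4a.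

## Logic of the disconnections

20 ⇒ 19. The four phenolic O–H bonds are traced to four O–CH2Ph bonds. One kind of protecting group for all free phenols allows a single neutral unmasking at the end, while O7 stays methyl throughout. The forward step must remove four benzyl groups without reducing either heterocycle and without acid or base at C2.

19 ⇒ 18. The C4 ketone and the C3–H bond are traced to the O–Si enol ether with C3=C4. This keeps C3 non-enolisable until the last moment. The forward step must be a protonation at C3, not a fluoride-induced enolate release, because a free C3 enolate could expel O1.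

18 ⇒ 17. The C3=C4 double bond is cut into two terminal alkenes, a vinyl group on C2 and a 1-silyloxyvinyl group on ring A. This removes ring C and leaves an acyclic aryl allyl ether with the stereocentre already in place. The forward step must favour ring closure over intermolecular metathesis and must not migrate the allyl double bond.

17 ⇒ 16. The O–Si bond is cut to give the methyl ketone. The demand is an enolisation that touches neither C2–H nor the flavone carbonyl, so a strong hindered base with a silyl chloride is chosen over a silyl triflate.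

16 ⇒ 13 + 15. The C2–O1 bond is cut between an allyl electrophile and a phenoxide. This is the most convergent cut, since it separates ring A from everything else and creates the only stereocentre in an irreversible, catalyst-controlled event. The forward step must be branched-selective and enantioselective and must be stopped before the product ether re-ionises.

13 ⇒ 12 ⇒ 11 ⇒ 10. The carbonate C–O bond, the carbinol C–H bond and the Cα=Cβ bond are cut in turn, reducing the allyl electrophile to an aryl aldehyde. The demand is that hydride and ylide reagents discriminate between the aldehyde or enal and the flavone carbonyl.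

10 ⇒ 9 ⇒ 8 ⇒ 7 + 5. The aldehyde is traced to its acetal, pyranone ring E is opened at O1–C2 to the β-diketone, and the diketone is cut at C2–C3 into a methyl ketone and a methyl ester. The aldehyde must be masked while the enolate is present, and the acid that closes ring E then removes the mask.

5 ⇒ 4 ⇒ 2 + 3. The acetal C–O bonds are cut, then the diaryl ether C–O bond, which is formed by displacement of fluoride para to a formyl group. This reaches two simple benzenes; the demand is only that the ester survives carbonate in a dipolar solvent.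

2 ⇒ 1, 7 ⇒ 6, 15 ⇒ 14. The benzyl O–C bonds are cut. Each benzylation relies on the different acidity and hydrogen bonding of the phenols (para to the carbonyl versus chelated ortho), so the forward steps need controlled stoichiometry.

## Other disconnections considered

Alternative 1: Ring B of the flavanone half is cut at C2′–C3′ and C4′–C5′, so it would be assembled from the 2-pyranone A1 (methyl coumalate) and the aryl ethynyl ether A2 of the catechol ring.
- Forward step: the electron-rich alkyne of A2 would add across C3 and C6 of electron-poor A1 in an inverse-demand Diels–Alder reaction (terminal alkyne carbon to C6, oxygen-bearing carbon to C3). Cycloreversion with loss of the lactone bridge would aromatise the adduct to benzoate A3, with the diaryl ether oxygen para to the ester.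
- In its favour: the step is metal-free and base-free, its regiochemistry follows from pairing the most nucleophilic alkyne carbon with the most electrophilic pyranone carbon, and it needs no activated aryl halide. A3 also carries two differentiated carbonyl termini, a point on which it equals 5.
- Against it here: ring B is a plain para-phenylene that 3 supplies in one displacement. A2 would take extra operations from a phenol, and aryl ynol ethers are sensitive to acid, water and heat, while the cycloaddition needs heating. In A3 the ester sits on ring B and the masked aldehyde on ring F, the reverse of 5, so the flavone would have to be built from an aldehyde and the ring B ester reduced later, next to a hydride-sensitive flavone or after reordering. C2 and ring C are untouched, so steps 10 to 12 would still be needed.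
- Comparison: in structure it solves a bond the chosen plan makes in one step. In mechanism it is the milder process and would be the better choice if ring B had no activating group, which does not apply here. In step economy it is at least three steps longer.

Alternative 2: The three bonds of flavone pyranone ring E are cut (C4–C4a, C3–C4, O1–C2), giving iodophenol A4, terminal alkyne A5 and carbon monoxide A6.
- Forward step: zerovalent palladium would insert into the C–I bond of A4 and A6 would insert to an acylpalladium species. Coupling with A5 would give an o-hydroxyaryl ynone, and 6-endo addition of the phenol would close ring E to A7, which is identical with 9.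
- In its favour: it is convergent, needs only an amine base and leaves the dioxolane intact. In functional-group tolerance it is equal to or better than the strong base and acid of step 5.
- Against it here: A4 requires iodination of a phloroglucinol dibenzyl ether ortho to the hydroxyl, in competition with the position between the two benzyloxy groups. The resulting iodide is electron-rich and flanked on both sides, which slows oxidative addition. A5 requires the ring F carbon to be an alkyne, which from 5 means reduction, oxidation and one-carbon homologation. The ynone can also close 5-exo to an aurone, and a toxic gas is needed.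
- Comparison: in structure both routes end at the same compound. In mechanism the alternative is milder in pH. In step economy step 5 is one telescoped operation from 5 and 7, and the alternative costs about three more steps. It has no bearing on C2 or on flavanone ring C, so it competes only with step 5 and could be grafted onto the chosen plan.

Alternative 3: O1–C8a and C4–C4a are cut, so ring A would arrive as aryne A10, generated from silylaryl triflate A9 by a fluoride source, and O1, C2, C3 and C4 would come from the (S)-β-hydroxy ester A8.
- Forward step: the alkoxide of A8 would add to the aryne carbon remote from the flanking methoxy group. The aryl anion formed next to that methoxy group would attack the ester and close ring C to A11.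
- In its favour: both bonds between ring A and ring C form in one operation. C2 is set earlier in A8 by reliable asymmetric ketone reduction or aldol chemistry, and its C–O bond is never broken, which equals the chosen plan in that respect. From 10 it would be about two steps shorter, which is better.
- Against it here: the alkoxide of A8 is a β-oxido ester, open to retro-aldol cleavage and to E1cB dehydration. The aryl anion can be quenched by the acidic α-methylene instead of acylating. A11 would be released as an enolisable β-aryloxy ketone in a medium that holds fluoride and the alkoxide expelled in the acylation, the very conditions for ring opening to the chalcone and loss of configuration. Ring A arrives as the 5,7-dimethyl ether, so a chelation-directed Lewis-acid demethylation at O5 is needed on the finished flavanone.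
- Comparison: in structure the alternative gives up the O5/O7 differentiation that 15 has from the start. In mechanism it is anionic and basic at the moment ring C forms, whereas metathesis is neutral and keeps C4 masked. In step economy the alternative is shorter. The chosen plan is preferred because it protects the one fragile element.

Key step: step 12

## Route

Step 1
Reactants: 1 methyl 3,4-dihydroxybenzoate
Product: 2 methyl 4-(benzyloxy)-3-hydroxybenzoate
Conditions: BnBr (1.05 equiv), NaHCO3 (1.5 equiv), NaI (cat.), DMF, 40 °C
Reagents that add atoms: benzyl bromide, BrCc1ccccc1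
Why: Williamson etherification; the 4-OH, para to the ester, is the more acidic phenol and the only one appreciably deprotonated by hydrogencarbonate, so monobenzylation at O4 should dominate.

Step 2
Reactants: 2 methyl 4-(benzyloxy)-3-hydroxybenzoate; 3 4-fluorobenzaldehyde
Product: 4 methyl 4-(benzyloxy)-3-(4-formylphenoxy)benzoate
Conditions: K2CO3 (1.5 equiv), dry DMF, 100 °C
Reagents that add atoms: none
Why: Nucleophilic aromatic substitution (addition–elimination); the para formyl group stabilises the Meisenheimer adduct and fluoride leaves, while the ester and benzyl ether are inert to dry carbonate.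

Step 3
Reactants: 4 methyl 4-(benzyloxy)-3-(4-formylphenoxy)benzoate
Product: 5 methyl 4-(benzyloxy)-3-[4-(1,3-dioxolan-2-yl)phenoxy]benzoate
Conditions: ethylene glycol (3 equiv), TsOH·H2O (5 mol %), toluene, reflux, Dean–Stark
Reagents that add atoms: ethylene glycol, OCCO
Why: Acid-catalysed acetalisation driven by azeotropic removal of water; it masks the aldehyde against the enolate of step 5 and leaves the benzoate untouched.

Step 4
Reactants: 6 2′,4′,6′-trihydroxyacetophenone
Product: 7 1-[2,4-bis(benzyloxy)-6-hydroxyphenyl]ethanone
Conditions: BnBr (2.05 equiv), K2CO3 (2.2 equiv), acetone, reflux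
Reagents that add atoms: benzyl bromide, BrCc1ccccc1
Why: Williamson etherification; the para OH and one of the two equivalent ortho OH groups react, and the last ortho OH is held in a hydrogen bond to the ketone and should remain free.

Step 5
Reactants: 7 1-[2,4-bis(benzyloxy)-6-hydroxyphenyl]ethanone; 5 methyl 4-(benzyloxy)-3-[4-(1,3-dioxolan-2-yl)phenoxy]benzoate
Product: 10 4-{2-(benzyloxy)-5-[5,7-bis(benzyloxy)-4-oxo-4H-chromen-2-yl]phenoxy}benzaldehyde, via β-diketone 8 (not isolated), via flavone acetal 9 (not isolated)
Conditions: LiN(SiMe3)2 (3.5 equiv), THF, −78 °C to rt; AcOH quench, solvent exchange; TsOH·H2O (0.3 equiv), toluene, 80 °C; then 2 M HCl–THF (1:4), rt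
Reagents that add atoms: water, O
Why: Crossed Claisen condensation of the phenoxide–enolate dianion of 7 with the ester gives the β-diketone; acid-catalysed cyclodehydration (phenol onto the distal carbonyl, then loss of water) closes pyranone ring E. Aqueous acid then hydrolyses the dioxolane, and benzyl aryl ethers should tolerate these mild acids.

Step 6
Reactants: 10 4-{2-(benzyloxy)-5-[5,7-bis(benzyloxy)-4-oxo-4H-chromen-2-yl]phenoxy}benzaldehyde
Product: 11 (2E)-3-(4-{2-(benzyloxy)-5-[5,7-bis(benzyloxy)-4-oxo-4H-chromen-2-yl]phenoxy}phenyl)prop-2-enal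
Conditions: Ph3P=CHCHO (1.15 equiv), toluene, 80 °C
Reagents that add atoms: (triphenylphosphoranylidene)acetaldehyde, O=CC=P(c1ccccc1)(c1ccccc1)c1ccccc1
Why: Wittig olefination with a stabilised ylide, E-selective; the ylide is too weak a nucleophile for the flavone carbonyl, and a small excess limits a second homologation of the enal.

Step 7
Reactants: 11 (2E)-3-(4-{2-(benzyloxy)-5-[5,7-bis(benzyloxy)-4-oxo-4H-chromen-2-yl]phenoxy}phenyl)prop-2-enal
Product: 12 5,7-bis(benzyloxy)-2-[4-(benzyloxy)-3-{4-[(1E)-3-hydroxyprop-1-en-1-yl]phenoxy}phenyl]-4H-chromen-4-one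
Conditions: NaBH4 (1.0 equiv), CeCl3·7H2O (1.0 equiv), MeOH–THF (1:1), −20 °C
Reagents that add atoms: none
Why: Luche reduction; the cerium salt directs hydride to the aldehyde carbon (1,2-addition), and at low temperature the flavone, a vinylogous ester, should not be reduced.

Step 8
Reactants: 12 5,7-bis(benzyloxy)-2-[4-(benzyloxy)-3-{4-[(1E)-3-hydroxyprop-1-en-1-yl]phenoxy}phenyl]-4H-chromen-4-one
Product: 13 (2E)-3-(4-{2-(benzyloxy)-5-[5,7-bis(benzyloxy)-4-oxo-4H-chromen-2-yl]phenoxy}phenyl)prop-2-en-1-yl methyl carbonate
Conditions: ClCO2Me (1.5 equiv), pyridine (3 equiv), DMAP (cat.), CH2Cl2, 0 °C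
Reagents that add atoms: methyl chloroformate, COC(=O)Cl
Why: O-Acylation of a primary allylic alcohol with a chloroformate; no other nucleophilic group is present.

Step 9
Reactants: 14 2′,6′-dihydroxy-4′-methoxyacetophenone
Product: 15 1-[2-(benzyloxy)-6-hydroxy-4-methoxyphenyl]ethanone
Conditions: BnBr (1.0 equiv), K2CO3 (1.1 equiv), acetone, reflux
Reagents that add atoms: benzyl bromide, BrCc1ccccc1
Why: Williamson monoetherification of a symmetrical diphenol; after the first benzylation the remaining OH is locked in a hydrogen bond to the ketone, so the second alkylation should be much slower.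

Step 10
Reactants: 13 (2E)-3-(4-{2-(benzyloxy)-5-[5,7-bis(benzyloxy)-4-oxo-4H-chromen-2-yl]phenoxy}phenyl)prop-2-en-1-yl methyl carbonate; 15 1-[2-(benzyloxy)-6-hydroxy-4-methoxyphenyl]ethanone
Product: 16 1-[2-(benzyloxy)-4-methoxy-6-{[(1S)-1-(4-{2-(benzyloxy)-5-[5,7-bis(benzyloxy)-4-oxo-4H-chromen-2-yl]phenoxy}phenyl)prop-2-en-1-yl]oxy}phenyl]ethanone
Conditions: 15 (1.5 equiv), LiOt-Bu (1.4 equiv), THF, rt; then 13, [Ir(cod)Cl]2 (2 mol %), (Sa,Sc,Sc)-O,O′-(1,1′-binaphthalene-2,2′-diyl) N,N-bis(1-phenylethyl)phosphoramidite (4 mol %, catalyst pre-activated with n-PrNH2), THF, rt to 40 °C, stopped at full conversion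
Reagents that add atoms: none
Why: Iridium-catalysed asymmetric allylic etherification; the cyclometalated iridium phosphoramidite ionises the linear carbonate to a π-allyl complex, and the aryloxide attacks its aryl-bearing terminus (branched selectivity) on the face fixed by the ligand, which sets C2 as S. Only the phenol is deprotonated by the alkoxide, so O-allylation and not enolate chemistry is expected.

Step 11
Reactants: 16 1-[2-(benzyloxy)-4-methoxy-6-{[(1S)-1-(4-{2-(benzyloxy)-5-[5,7-bis(benzyloxy)-4-oxo-4H-chromen-2-yl]phenoxy}phenyl)prop-2-en-1-yl]oxy}phenyl]ethanone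
Product: 17 5,7-bis(benzyloxy)-2-{4-(benzyloxy)-3-[4-((1S)-1-{3-(benzyloxy)-2-[1-(tert-butyldimethylsilyloxy)ethenyl]-5-methoxyphenoxy}prop-2-en-1-yl)phenoxy]phenyl}-4H-chromen-4-one
Conditions: KN(SiMe3)2 (1.2 equiv), THF, −78 °C; TBSCl (1.5 equiv), −78 to 0 °C; pH 7 buffer
Reagents that add atoms: tert-butyldimethylsilyl chloride, CC(C)(C)[Si](C)(C)Cl
Why: Kinetic deprotonation of the methyl ketone, the only acidic C–H, and O-silylation of the potassium enolate; C2–H is far less acidic and the enolate has no β-leaving group. A silyl triflate with an amine is avoided because it would silylate the flavone carbonyl to a flavylium ion that the new enol ether could attack.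

Step 12
Reactants: 17 5,7-bis(benzyloxy)-2-{4-(benzyloxy)-3-[4-((1S)-1-{3-(benzyloxy)-2-[1-(tert-butyldimethylsilyloxy)ethenyl]-5-methoxyphenoxy}prop-2-en-1-yl)phenoxy]phenyl}-4H-chromen-4-one
Product: 18 (2S)-5-(benzyloxy)-2-(4-{2-(benzyloxy)-5-[5,7-bis(benzyloxy)-4-oxo-4H-chromen-2-yl]phenoxy}phenyl)-4-(tert-butyldimethylsilyloxy)-7-methoxy-2H-chromene
Conditions: (H2IMes)(PCy3)Cl2Ru=CHPh (second-generation Grubbs catalyst, 10 mol % in two portions), 1,4-benzoquinone (20 mol %), degassed toluene (0.005 M), 60 °C, dark; ethyl vinyl ether quench, Et3N-treated silica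
Reagents that add atoms: none
Why: The ruthenium benzylidene should exchange with the monosubstituted vinyl group on C2 to give an alkylidene at C3; intramolecular [2+2] addition to the 1,1-disubstituted silyl enol ether (ruthenium on the terminal CH2, C3 bonding to C4) gives a ruthenacyclobutane whose cycloreversion forms C3=C4 and Ru=CH2, which carries the chain and releases ethylene. The closest known reaction type is ring-closing metathesis of silyl enol ethers with terminal alkenes to cyclic silyl enol ethers, including benzo-fused six-membered heterocycles, with this catalyst. Ring C closes as a six-membered ring by metathesis of a 1,7-diene, the new double bond being endocyclic. No stereocentre is formed; C2, set in step 10, takes no part in bond making or breaking and stays S. Cyclisation must beat cross-metathesis, which high dilution and the ortho placement of both alkenes on ring A (the two flanking oxygens twist the enol ether towards the allyl group) should secure. Initiation at the hindered enol ether, which would lead to an inert oxygen-substituted carbene, is disfavoured sterically. Ruthenium hydride migration of the allyl double bond, which would destroy C2, is suppressed by benzoquinone; moderate temperature and exclusion of light guard against 6π ring opening of the 2H-chromene. The flavone C2=C3 bond is trisubstituted, electron-poor and endocyclic and should not react.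

Step 13
Reactants: 18 (2S)-5-(benzyloxy)-2-(4-{2-(benzyloxy)-5-[5,7-bis(benzyloxy)-4-oxo-4H-chromen-2-yl]phenoxy}phenyl)-4-(tert-butyldimethylsilyloxy)-7-methoxy-2H-chromene
Product: 19 (2S)-5-(benzyloxy)-2-(4-{2-(benzyloxy)-5-[5,7-bis(benzyloxy)-4-oxo-4H-chromen-2-yl]phenoxy}phenyl)-7-methoxy-2,3-dihydro-4H-chromen-4-one
Conditions: 1 M HCl–THF (1:10), 0 °C to rt
Reagents that add atoms: none
Why: Acid-catalysed hydrolysis of a silyl enol ether: protonation at C3 gives a silyloxy-stabilised cation that loses silicon to water. No C3 enolate is formed, so the E1cB opening of ring C that unbuffered fluoride could trigger is excluded and C2 stays S.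

Step 14
Reactants: 19 (2S)-5-(benzyloxy)-2-(4-{2-(benzyloxy)-5-[5,7-bis(benzyloxy)-4-oxo-4H-chromen-2-yl]phenoxy}phenyl)-7-methoxy-2,3-dihydro-4H-chromen-4-one
Product: 20 (2S)-2-{4-[5-(5,7-dihydroxy-4-oxo-4H-chromen-2-yl)-2-hydroxyphenoxy]phenyl}-5-hydroxy-7-methoxy-2,3-dihydro-4H-chromen-4-one
Conditions: H2 (1 atm), Pd/C (10 wt %), EtOAc–THF–MeOH, rt, stopped when the last benzyl ether is gone
Reagents that add atoms: none
Why: Heterogeneous catalytic hydrogenolysis of four benzyl aryl ethers under neutral conditions; the chelated aryl ketone, the flavone C2=C3 bond and the cyclic benzylic C2–O1 bond react more slowly, and the neutral medium cannot epimerise C2.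

## Compound list

1 | methyl 3,4-dihydroxybenzoate | COC(=O)c1ccc(O)c(O)c1 | starting material
2 | methyl 4-(benzyloxy)-3-hydroxybenzoate | COC(=O)c1ccc(OCc2ccccc2)c(O)c1 | intermediate
3 | 4-fluorobenzaldehyde | O=Cc1ccc(F)cc1 | starting material
4 | methyl 4-(benzyloxy)-3-(4-formylphenoxy)benzoate | COC(=O)c1ccc(OCc2ccccc2)c(Oc2ccc(C=O)cc2)c1 | intermediate
5 | methyl 4-(benzyloxy)-3-[4-(1,3-dioxolan-2-yl)phenoxy]benzoate | COC(=O)c1ccc(OCc2ccccc2)c(Oc2ccc(C3OCCO3)cc2)c1 | intermediate
6 | 2′,4′,6′-trihydroxyacetophenone | CC(=O)c1c(O)cc(O)cc1O | starting material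
7 | 1-[2,4-bis(benzyloxy)-6-hydroxyphenyl]ethanone | CC(=O)c1c(O)cc(OCc2ccccc2)cc1OCc1ccccc1 | intermediate
8 | 1-[2,4-bis(benzyloxy)-6-hydroxyphenyl]-3-{4-(benzyloxy)-3-[4-(1,3-dioxolan-2-yl)phenoxy]phenyl}propane-1,3-dione (β-diketone) | O=C(CC(=O)c1ccc(OCc2ccccc2)c(Oc2ccc(C3OCCO3)cc2)c1)c1c(O)cc(OCc2ccccc2)cc1OCc1ccccc1 | intermediate
9 | 5,7-bis(benzyloxy)-2-{4-(benzyloxy)-3-[4-(1,3-dioxolan-2-yl)phenoxy]phenyl}-4H-chromen-4-one (flavone acetal) | O=c1cc(-c2ccc(OCc3ccccc3)c(Oc3ccc(C4OCCO4)cc3)c2)oc2cc(OCc3ccccc3)cc(OCc3ccccc3)c12 | intermediate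
10 | 4-{2-(benzyloxy)-5-[5,7-bis(benzyloxy)-4-oxo-4H-chromen-2-yl]phenoxy}benzaldehyde | O=Cc1ccc(Oc2cc(-c3cc(=O)c4c(OCc5ccccc5)cc(OCc5ccccc5)cc4o3)ccc2OCc2ccccc2)cc1 | intermediate
11 | (2E)-3-(4-{2-(benzyloxy)-5-[5,7-bis(benzyloxy)-4-oxo-4H-chromen-2-yl]phenoxy}phenyl)prop-2-enal | O=C/C=C/c1ccc(Oc2cc(-c3cc(=O)c4c(OCc5ccccc5)cc(OCc5ccccc5)cc4o3)ccc2OCc2ccccc2)cc1 | intermediate
12 | 5,7-bis(benzyloxy)-2-[4-(benzyloxy)-3-{4-[(1E)-3-hydroxyprop-1-en-1-yl]phenoxy}phenyl]-4H-chromen-4-one | OC/C=C/c1ccc(Oc2cc(-c3cc(=O)c4c(OCc5ccccc5)cc(OCc5ccccc5)cc4o3)ccc2OCc2ccccc2)cc1 | intermediate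
13 | (2E)-3-(4-{2-(benzyloxy)-5-[5,7-bis(benzyloxy)-4-oxo-4H-chromen-2-yl]phenoxy}phenyl)prop-2-en-1-yl methyl carbonate | COC(=O)OC/C=C/c1ccc(Oc2cc(-c3cc(=O)c4c(OCc5ccccc5)cc(OCc5ccccc5)cc4o3)ccc2OCc2ccccc2)cc1 | intermediate
14 | 2′,6′-dihydroxy-4′-methoxyacetophenone | COc1cc(O)c(C(C)=O)c(O)c1 | starting material
15 | 1-[2-(benzyloxy)-6-hydroxy-4-methoxyphenyl]ethanone | COc1cc(O)c(C(C)=O)c(OCc2ccccc2)c1 | intermediate
16 | 1-[2-(benzyloxy)-4-methoxy-6-{[(1S)-1-(4-{2-(benzyloxy)-5-[5,7-bis(benzyloxy)-4-oxo-4H-chromen-2-yl]phenoxy}phenyl)prop-2-en-1-yl]oxy}phenyl]ethanone | CC(=O)c1c(OCc2ccccc2)cc(OC)cc1O[C@H](c1ccc(Oc2cc(-c3cc(=O)c4c(OCc5ccccc5)cc(OCc5ccccc5)cc4o3)ccc2OCc2ccccc2)cc1)C=C | intermediate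
17 | 5,7-bis(benzyloxy)-2-{4-(benzyloxy)-3-[4-((1S)-1-{3-(benzyloxy)-2-[1-(tert-butyldimethylsilyloxy)ethenyl]-5-methoxyphenoxy}prop-2-en-1-yl)phenoxy]phenyl}-4H-chromen-4-one | C=C(O[Si](C)(C)C(C)(C)C)c1c(OCc2ccccc2)cc(OC)cc1O[C@H](c1ccc(Oc2cc(-c3cc(=O)c4c(OCc5ccccc5)cc(OCc5ccccc5)cc4o3)ccc2OCc2ccccc2)cc1)C=C | intermediate
18 | (2S)-5-(benzyloxy)-2-(4-{2-(benzyloxy)-5-[5,7-bis(benzyloxy)-4-oxo-4H-chromen-2-yl]phenoxy}phenyl)-4-(tert-butyldimethylsilyloxy)-7-methoxy-2H-chromene | COc1cc(OCc2ccccc2)c2c(c1)O[C@H](c1ccc(Oc3cc(-c4cc(=O)c5c(OCc6ccccc6)cc(OCc6ccccc6)cc5o4)ccc3OCc3ccccc3)cc1)C=C2O[Si](C)(C)C(C)(C)C | intermediate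
19 | (2S)-5-(benzyloxy)-2-(4-{2-(benzyloxy)-5-[5,7-bis(benzyloxy)-4-oxo-4H-chromen-2-yl]phenoxy}phenyl)-7-methoxy-2,3-dihydro-4H-chromen-4-one | COc1cc(OCc2ccccc2)c2c(c1)O[C@H](c1ccc(Oc3cc(-c4cc(=O)c5c(OCc6ccccc6)cc(OCc6ccccc6)cc5o4)ccc3OCc3ccccc3)cc1)CC2=O | intermediate
20 | (2S)-2-{4-[5-(5,7-dihydroxy-4-oxo-4H-chromen-2-yl)-2-hydroxyphenoxy]phenyl}-5-hydroxy-7-methoxy-2,3-dihydro-4H-chromen-4-one | COc1cc(O)c2c(c1)O[C@H](c1ccc(Oc3cc(-c4cc(=O)c5c(O)cc(O)cc5o4)ccc3O)cc1)CC2=O | target

## Step count and risks

Total step count: 14. Longest linear sequence: 12 steps (1, 2, 3, 5, 6, 7, 8, 10, 11, 12, 13, 14); steps 4 and 9 are side branches.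

Least certain steps:

**Step 12 (key step).**
- Risk: slow ring closure. The enol ether is 1,1-disubstituted and flanked by two ortho oxygens, and the product has a peri contact between the silyloxy group at C4 and the benzyloxy group at C5. Intermolecular metathesis through the allyl alkenes or catalyst decay could then take over.
- Second risk: double-bond migration of the allyl ether by ruthenium hydrides, which would erase C2.
- Fallback: setting out from 15 and 10, a Claisen–Schmidt condensation (KOH, EtOH–THF, rt) should give the 2′-hydroxychalcone F1. Buffered oxa-Michael cyclisation (NaOAc, EtOH, reflux) should give the racemic tetra-O-benzyl flavanone F2. Preparative chromatography on a polysaccharide chiral stationary phase should then deliver the S enantiomer, which is 19, where the route is rejoined. The R enantiomer can be returned to the F1/F2 equilibrium and recycled. This gives up catalytic control of C2 but needs no metathesis.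

**Step 10.**
- Risk: erosion of branched selectivity and of enantiomeric purity. The chelated, electron-poor 2-acylaryloxide is a weak nucleophile and a good leaving group, and the ring B aryloxy group stabilises the allyl cation, so the product ether can re-ionise on the catalyst.
- Fallback: setting out from 10, CH2=CHMgBr (THF, −78 °C) should add to the aldehyde only and give the racemic allylic alcohol F3. Acylation with vinyl acetate and Candida antarctica lipase B should convert the R enantiomer into the acetate F4, separable from the unreacted S alcohol. K2CO3 in MeOH should release the (R)-alcohol F5. Mitsunobu etherification of 15 with F5 (PPh3, DIAD, toluene, 0 °C) should then give 16 with inversion at carbon, where the route is rejoined.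

**Step 5.**
- Risk: incomplete acylation of the dianion by an electron-rich, hindered benzoate, and partial loss of the peri 5-O-benzyl group during the acid stage.
- Fallback: setting out from 5, saponification (LiOH, THF–H2O, acidified only to pH 5 so that the acetal survives) should give the acid F6. Esterification of the phenol of 7 (EDC·HCl, DMAP, CH2Cl2) should give the aryl ester F7. Baker–Venkataraman acyl migration (KOt-Bu, THF, 0 °C to rt) should give 8, which rejoins step 5 at its cyclodehydration stage.

**Step 14.**
- Risk: over-reduction, namely saturation of the flavone C2=C3 bond or hydrogenolytic opening of the benzylic C2–O1 bond, before the slowest benzyl ether is removed.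
- Fallback: setting out from 19, Lewis-acid debenzylation with BCl3 and pentamethylbenzene as cation scavenger (CH2Cl2, −78 °C) should give 20 directly. The 7-methyl ether is not chelated and should survive. The low temperature is needed because a Lewis acid on the C4 carbonyl also activates ring C towards opening.

## Further compounds

F1 | step 12 | (2E)-1-[2-(benzyloxy)-6-hydroxy-4-methoxyphenyl]-3-(4-{2-(benzyloxy)-5-[5,7-bis(benzyloxy)-4-oxo-4H-chromen-2-yl]phenoxy}phenyl)prop-2-en-1-one | COc1cc(O)c(C(=O)/C=C/c2ccc(Oc3cc(-c4cc(=O)c5c(OCc6ccccc6)cc(OCc6ccccc6)cc5o4)ccc3OCc3ccccc3)cc2)c(OCc2ccccc2)c1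
F2 | step 12 | racemic 5-(benzyloxy)-2-(4-{2-(benzyloxy)-5-[5,7-bis(benzyloxy)-4-oxo-4H-chromen-2-yl]phenoxy}phenyl)-7-methoxy-2,3-dihydro-4H-chromen-4-one | COc1cc(OCc2ccccc2)c2c(c1)OC(c1ccc(Oc3cc(-c4cc(=O)c5c(OCc6ccccc6)cc(OCc6ccccc6)cc5o4)ccc3OCc3ccccc3)cc1)CC2=O
F3 | step 10 | racemic 5,7-bis(benzyloxy)-2-{4-(benzyloxy)-3-[4-(1-hydroxyprop-2-en-1-yl)phenoxy]phenyl}-4H-chromen-4-one | C=CC(O)c1ccc(Oc2cc(-c3cc(=O)c4c(OCc5ccccc5)cc(OCc5ccccc5)cc4o3)ccc2OCc2ccccc2)cc1
F4 | step 10 | (1R)-1-(4-{2-(benzyloxy)-5-[5,7-bis(benzyloxy)-4-oxo-4H-chromen-2-yl]phenoxy}phenyl)prop-2-en-1-yl acetate | CC(=O)O[C@@H](c1ccc(Oc2cc(-c3cc(=O)c4c(OCc5ccccc5)cc(OCc5ccccc5)cc4o3)ccc2OCc2ccccc2)cc1)C=C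
F5 | step 10 | 5,7-bis(benzyloxy)-2-[4-(benzyloxy)-3-{4-[(1R)-1-hydroxyprop-2-en-1-yl]phenoxy}phenyl]-4H-chromen-4-one | O[C@@H](c1ccc(Oc2cc(-c3cc(=O)c4c(OCc5ccccc5)cc(OCc5ccccc5)cc4o3)ccc2OCc2ccccc2)cc1)C=C
F6 | step 5 | 4-(benzyloxy)-3-[4-(1,3-dioxolan-2-yl)phenoxy]benzoic acid | O=C(O)c1ccc(OCc2ccccc2)c(Oc2ccc(C3OCCO3)cc2)c1
F7 | step 5 | 2-acetyl-3,5-bis(benzyloxy)phenyl 4-(benzyloxy)-3-[4-(1,3-dioxolan-2-yl)phenoxy]benzoate | CC(=O)c1c(OC(=O)c2ccc(OCc3ccccc3)c(Oc3ccc(C4OCCO4)cc3)c2)cc(OCc2ccccc2)cc1OCc1ccccc1
F0 | step 14 | none | none
A1 | alternative 1 | methyl coumalate (methyl 2-oxo-2H-pyran-5-carboxylate) | COC(=O)C1=COC(=O)C=C1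
A2 | alternative 1 | 2-[4-(benzyloxy)-3-(ethynyloxy)phenyl]-1,3-dioxolane | C#COc1cc(C2OCCO2)ccc1OCc1ccccc1
A3 | alternative 1 | methyl 4-[2-(benzyloxy)-5-(1,3-dioxolan-2-yl)phenoxy]benzoate | COC(=O)c1ccc(Oc2cc(C3OCCO3)ccc2OCc2ccccc2)cc1
A4 | alternative 2 | 3,5-bis(benzyloxy)-2-iodophenol | Oc1cc(OCc2ccccc2)cc(OCc2ccccc2)c1I
A5 | alternative 2 | 2-{4-[2-(benzyloxy)-5-ethynylphenoxy]phenyl}-1,3-dioxolane | C#Cc1ccc(OCc2ccccc2)c(Oc2ccc(C3OCCO3)cc2)c1
A6 | alternative 2 | carbon monoxide | [C-]#[O+]
A7 | alternative 2 | 5,7-bis(benzyloxy)-2-{4-(benzyloxy)-3-[4-(1,3-dioxolan-2-yl)phenoxy]phenyl}-4H-chromen-4-one | O=c1cc(-c2ccc(OCc3ccccc3)c(Oc3ccc(C4OCCO4)cc3)c2)oc2cc(OCc3ccccc3)cc(OCc3ccccc3)c12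
A8 | alternative 3 | methyl (3S)-3-(4-{2-(benzyloxy)-5-[5,7-bis(benzyloxy)-4-oxo-4H-chromen-2-yl]phenoxy}phenyl)-3-hydroxypropanoate | COC(=O)C[C@H](O)c1ccc(Oc2cc(-c3cc(=O)c4c(OCc5ccccc5)cc(OCc5ccccc5)cc4o3)ccc2OCc2ccccc2)cc1
A9 | alternative 3 | 3,5-dimethoxy-2-(trimethylsilyl)phenyl trifluoromethanesulfonate | COc1cc(OC)c([Si](C)(C)C)c(OS(=O)(=O)C(F)(F)F)c1
A10 | alternative 3 | 3,5-dimethoxybenzyne | COC1=CC(OC)=CC#C1
A11 | alternative 3 | (2S)-2-(4-{2-(benzyloxy)-5-[5,7-bis(benzyloxy)-4-oxo-4H-chromen-2-yl]phenoxy}phenyl)-5,7-dimethoxy-2,3-dihydro-4H-chromen-4-one | COc1cc(OC)c2c(c1)O[C@H](c1ccc(Oc3cc(-c4cc(=O)c5c(OCc6ccccc6)cc(OCc6ccccc6)cc5o4)ccc3OCc3ccccc3)cc1)CC2=O
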